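Start from what a flask's substrate does per unit of itself, and hold that against the partner charged.

| flask | substrate | partner | reagent | remark | time |
|---|---|---|---|---|---|
| zeta | 0.30 M | 0.58 M | 1.2 M | run made earlier |  |
| midnight | 0.30 M | 0.390 M | 1.20 M |  | 15 h |
| autumn | 0.60 M | 0.390 M | 1.20 M |  | 15 h |
| summer | 1.2 M | 0.390 M | 1.20 M |  | 15 h |

- zeta (time / h: target / %, substrate / %): 1.50: 4.6, 86.2; 3.00: 16.1, 77.8; 5.00: 30.0, 65.7; 6.00: 32.0, 61.9; 8.00: 43.8, 52.7; 10.0: 47.7, 49.1

(scatter of a reading: 1 percentage point)

- what was read earlier has a scatter of 1 percentage point, one standard deviation
- "hardly changes" means that all values lie within two and a half points (for a concentration: within two and a half percent of the largest)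

* [target] at the end for midnight, autumn, summer, in this order
* the course of these numbers from the first flask to the last (rises, then falls / falls, then rises / rises all the way / hardly changes / falls all the way)

Zeta and midnight looked nearly the same. They shared substrate and reagent charges and differed in partner, 0.58 M against 0.390 M. Zeta's substrate stood at 49.1% after 10.0 h. From that reading I kept 0.0711 /h as f, the fractional pace of the substrate, my name for a pseudo-first-order constant: ln of charge over what is left, divided by the time. I assumed f held for every flask here. That put 34.4% of substrate left after 15 h.

Zeta's target and substrate fell short of the charge by a gap g, 3.2 percentage points at its last reading, and I carried that too. Zeta had turned 0.153 M of substrate, less than its partner charge. My reckoning put midnight at 0.187 M of target, also less than its partner charge, so I expected midnight to follow zeta's course. It put autumn at 0.374 M, just under the partner charge. Summer's first answer was 0.749 M, more than the partner charged. I put that back, assumed one partner per target, and took 0.390 M as my ceiling for summer.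

The forecast gave 0.14 M, 0.24 M and 0.34 M, rises all the way: “target rises with diminishing returns”. My figures stood above these, and they also rose from flask to flask.

The flasks gave 0.183 M, 0.237 M and 0.212 M, so the row rises, then falls.

    substrate + reagent → open intermediate (k = 0.0780 /M/h)
    reagent + partner → second intermediate (k = 0.0810 /M/h)
    open intermediate + second intermediate → target (k = 11.0 /M/h)
    substrate + open intermediate → side product (k = 0.0860 /M/h)

Carried to the end of midnight, f gave 34.4% of substrate left, against 33.6% in the flask. Summer held 36.3% against the same 34.4% from f, yet summer's target came out at 0.212 M, below my ceiling. Part of that shortfall came from the falling level of reagent together with the time given: summer with reagent held reached 0.297 M, and summer at 150 h reached 0.342 M. At the end, reagent in summer stood at 32.0% of its own charge, less than the 62.0% in midnight.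

The runs were computed on assumed constants.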